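In the flask, target cannot exceed 0.0200 M: each one takes one coupling partner.

solid substrate 0.020 M; coupling partner 0.0200 M; time 2.5 h

    coupling partner ⇌ dormant form (K1 = 3.0, k1 = 0.015 min⁻¹)
    solid product ⇌ target, rate k2*(cs2 - [target]) while solid is left; crystals form when [target] > cs2 (cs2 = 0.37 mM, k2 = 2.7 min⁻¹)
    solid substrate ⇌ dissolved substrate, rate k3*(cs3 - [dissolved substrate]) while solid is left; crystals form when [dissolved substrate] > cs3 (cs3 = 13 mM, k3 = 0.013 min⁻¹)
    dissolved substrate + coupling partner → target (k4 = 130 M⁻¹ min⁻¹)

- for target the solid product is counted in
- as a solid, counted per litre of solution: solid substrate, solid product
- at the start none of the solid substrate is in solution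
- dissolved substrate means what is dissolved; the solid is not counted in it
- run time (flask): 2.5 h

- how much target and solid product together there is at 2.5 h, in percent of the solid substrate charged
- concentration of dissolved substrate in solution at 15 min, in percent of saturation
- the change that raises the amount of target and solid product together at 2.5 h, in percent of the solid substrate charged most ("none" if none brings more than 2 percentage points) (noon / summer / winter / autumn / none)
- amount of target and solid product together at 2.5 h, in percent of the solid substrate charged, after summer

- **First instants:** With coupling partner as charged, dissolved substrate couples with a half-life of 0.27 min, shorter than the 53.3 min of dissolving. So in these instants dissolving is the rate-limiting step, and I take target to form at r, the dissolution coefficient times the solubility: 0.169 mM min⁻¹. Meanwhile coupling partner leaks into dormant form.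
- **At 15 min:** I drop the way back from dormant form. Free coupling partner B is then 13.7 mM. Dissolved substrate sits where r equals coupling, which I reckon as 0.730% of saturation.
- **Middle:** My free coupling partner reaches zero at t* = 68.0 min, before the solid is used up at 118 min. In my reckoning dormant form then holds 8.50 mM.
- **End:** Dormant form returns at 0.00500 min⁻¹. That leaves D = 5.64 mM, the parked remainder: coupling partner still dormant at the end.
- **My answer:** I take free coupling partner as nil, so target is the coupling partner charged minus D, and I reckon y at 71.8%. Summer moves material between target and solid product, which are counted together, so it gives the same figure.
- **Other changes:** Noon doubles r, and the same reckoning gives 83.4%. For winter, I reckon the charge minus its own D at 22.1 mM, more than the 0.020 M of solid substrate. So I choose winter.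
- **The forecast:** It gives y 74.5%, sat 0.71%, best winter and yb 74.5%, holding that “the slow release from the dormant form limits the yield”. Its free partner lasts to about 77 min against my 68.0 min, and its y is above my 71.8%.
- **The flask:** It gives y 74.0%, sat 0.703%, best winter (a gain of 26 percentage points, against 9.8 points for noon) and yb 74.0%. At 2.50 h dormant form stands at 0.00517 M against my D of 5.64 mM. Solid substrate is at 0%, and 26.0% waits as dissolved substrate, so the shortfall is still in the flask.
- **A second flask:** With 0.050 M of solid substrate, the solid outlasts the run. The charge of coupling partner and r are unchanged, so my D is unchanged and I reckon y at 28.7%. At 2.50 h that flask holds 0.00516 M of dormant form and 57.2% of its charge as solid substrate, and its y is 29.6%.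

(All constants are assumed; the run is a simulation.)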